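The isoflavone is disconnected at two bonds of ring C, C4–C4a and O1–C2. The feature exploited is that the C4 carbonyl sits on C4a of the resorcinol-derived ring A, ortho to O1 on C8a and para to the 7-OH on C7, which is where an acyl group arrives when a resorcinol monoester undergoes an O-to-C shift. Irradiation of the 3-hydroxyphenyl ester of an (E)-2-aryl-3-methoxyacrylic acid should therefore move the acyl group onto carbon and, once the liberated phenol displaces the β-methoxy group, close the pyranone in the same flask. The chromene-bearing acid is assembled from methyl homovanillate by propargylation, Claisen cyclisation, formylation/O-methylation and saponification.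

Key step: step 6

Remarks on the chemistry:
- The target has no stereocentre or other stereogenic element, so it is one achiral compound and no enantioselective step is needed. The only stereodescriptor in the route is the E geometry of the β-methoxyacrylate, which disappears in the last step.
- Positions of the resorcinol ester ring are counted C1 (acyloxy) and C3 (free hydroxyl). Acyl return to C6 (ortho to the ester oxygen) and to C4 (para to it, ortho to the free hydroxyl) gives one and the same 2,4-dihydroxyaryl ketone. Only return to C2, between the two oxygens, is a regiochemical leak, and the free hydroxyl is what makes the two productive pathways converge.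

Step 1
Reactants: 1 methyl homovanillate; 2 3-chloro-3-methylbut-1-yne
Product: 3 methyl 2-{3-methoxy-4-[(2-methylbut-3-yn-2-yl)oxy]phenyl}acetate
Conditions: 2 (2 equiv), K2CO3, KI, CuI (cat.), acetone, reflux
Reagents that add atoms: none
Why: Copper-assisted Williamson-type O-alkylation of the phenoxide by the tertiary propargylic chloride is the standard entry to aryl 1,1-dimethylpropargyl ethers, and the methyl ester is inert to K2CO3 in acetone.

Step 2
Reactants: 3 methyl 2-{3-methoxy-4-[(2-methylbut-3-yn-2-yl)oxy]phenyl}acetate
Product: 6 methyl 2-(8-methoxy-2,2-dimethyl-2H-chromen-6-yl)acetate, via allenylphenol 4 (not isolated), via quinone methide 5 (not isolated)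
Conditions: o-xylene, 140 °C
Reagents that add atoms: none
Why: Aromatic propargyl Claisen rearrangement to the only free ortho carbon (the other carries OMe) should give allenylphenol 4 after tautomerisation, and its 1,5-hydrogen shift to (Z)-quinone methide 5 followed by oxa-6π electrocyclisation closes the 2,2-dimethyl-2H-chromene in the established thermal cascade.

Step 3
Reactants: 6 methyl 2-(8-methoxy-2,2-dimethyl-2H-chromen-6-yl)acetate; 7 methyl formate
Product: 9 methyl (E)-3-methoxy-2-(8-methoxy-2,2-dimethyl-2H-chromen-6-yl)acrylate, via sodium enolate 8 (not isolated)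
Conditions: NaH, 7 (excess), DMF, 0 °C → rt; evaporate excess 7; then Me2SO4, rt
Reagents that add atoms: dimethyl sulfate, COS(=O)(=O)OC
Why: Crossed Claisen condensation of the ester enolate with the non-enolisable formate is driven by formation of the stabilised enolate 8, whose oxygen is then methylated by dimethyl sulfate in DMF to the vinylogous carbonate, the E isomer (OMe anti to the ester) being the one this sequence is known to favour.

Step 4
Reactants: 9 methyl (E)-3-methoxy-2-(8-methoxy-2,2-dimethyl-2H-chromen-6-yl)acrylate
Product: 10 (E)-3-methoxy-2-(8-methoxy-2,2-dimethyl-2H-chromen-6-yl)acrylic acid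
Conditions: LiOH·H2O, THF/MeOH/H2O, 40 °C; then 1 M HCl to pH 3, 0 °C
Reagents that add atoms: lithium hydroxide, [Li+].[OH-]
Why: Saponification (BAc2) of methyl (E)-β-methoxyacrylates to the free acids is established chemistry, and neither the chromene nor the enol ether should suffer during the brief cold acidification.

Step 5
Reactants: 10 (E)-3-methoxy-2-(8-methoxy-2,2-dimethyl-2H-chromen-6-yl)acrylic acid; 11 resorcinol
Product: 12 3-hydroxyphenyl (E)-3-methoxy-2-(8-methoxy-2,2-dimethyl-2H-chromen-6-yl)acrylate
Conditions: 11 (5 equiv), DCC, DMAP (cat.), THF, 0 °C → rt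
Reagents that add atoms: none
Why: Steglich esterification through the O-acylisourea and the acylpyridinium ion acylates a phenol under neutral conditions that spare the acid-sensitive chromene, and the fivefold excess of the symmetrical diol should hold acylation at one oxygen.

Step 6
Reactants: 12 3-hydroxyphenyl (E)-3-methoxy-2-(8-methoxy-2,2-dimethyl-2H-chromen-6-yl)acrylate
Product: 15 7-hydroxy-3-(8-methoxy-2,2-dimethyl-2H-chromen-6-yl)-4H-chromen-4-one, via dihydroxyaryl ketone 13 (not isolated), via methoxychromanone adduct 14 (not isolated)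
Conditions: hν (254 nm, quartz), degassed MeCN (ca. 2 mM), 20 °C; then Et3N, 40 °C, dark
Reagents that add atoms: none
Why: Proposed new method: excitation should cleave the ArO–C(=O) bond homolytically to a caged 3-hydroxyphenoxyl/acyl radical pair that recombines at ring carbon and tautomerises to ketone 13 (C4–C4a bond), the closest known reaction type being the photo-Fries rearrangement of resorcinol monoesters to 2,4-dihydroxyaryl ketones and of aryl cinnamates or 3-methylbut-2-enoates to o-hydroxyaryl enones. What is new is that the β-methoxy group should turn the oxa-Michael closure known for such enones into an addition–elimination that ends at the chromone. Ring C closes by 6-endo-trig attack of the ortho hydroxyl oxygen of 13 on the β-carbon (O1–C2 bond) to give 14, and E1cB loss of methanol, helped by the Et3N added once the lamp is off, completes the pyranone. No stereocentre remains, since both centres of 14 are erased on elimination and E/Z photoisomerisation of the acrylate is without consequence. The selectivity needed is recombination away from C2 of the resorcinol ring: because the C3 hydroxyl is left free, acyl return to C6 and to C4 gives the same ketone 13, so only the hindered C2 between the two oxygens leads off course, to the 5-hydroxy isomer. Decarbonylation is not expected, because the α,β-unsaturated acyl radical would have to give a vinyl radical.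

Compound list
1 | methyl homovanillate (methyl 2-(4-hydroxy-3-methoxyphenyl)acetate) | COC(=O)Cc1ccc(O)c(OC)c1 | starting material
2 | 3-chloro-3-methylbut-1-yne | CC(C)(Cl)C#C | starting material
3 | methyl 2-{3-methoxy-4-[(2-methylbut-3-yn-2-yl)oxy]phenyl}acetate | COC(=O)Cc1ccc(OC(C)(C)C#C)c(OC)c1 | intermediate
4 | methyl 2-[4-hydroxy-3-methoxy-5-(3-methylbuta-1,2-dien-1-yl)phenyl]acetate (allenylphenol) | COC(=O)Cc1cc(OC)c(O)c(C=C=C(C)C)c1 | intermediate
5 | methyl 2-[(3Z)-5-methoxy-3-(3-methylbut-2-en-1-ylidene)-4-oxocyclohexa-1,5-dien-1-yl]acetate (quinone methide) | COC(=O)CC1=C/C(=C/C=C(C)C)C(=O)C(OC)=C1 | intermediate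
6 | methyl 2-(8-methoxy-2,2-dimethyl-2H-chromen-6-yl)acetate | COC(=O)Cc1cc(OC)c2OC(C)(C)C=Cc2c1 | intermediate
7 | methyl formate | COC=O | starting material
8 | sodium 3-methoxy-2-(8-methoxy-2,2-dimethyl-2H-chromen-6-yl)-3-oxoprop-1-en-1-olate (delocalised enolate, geometry not fixed) | COC(=O)C(=C[O-])c1cc(OC)c2OC(C)(C)C=Cc2c1.[Na+] | intermediate
9 | methyl (E)-3-methoxy-2-(8-methoxy-2,2-dimethyl-2H-chromen-6-yl)acrylate | CO/C=C(\c1cc(OC)c2OC(C)(C)C=Cc2c1)C(=O)OC | intermediate
10 | (E)-3-methoxy-2-(8-methoxy-2,2-dimethyl-2H-chromen-6-yl)acrylic acid | CO/C=C(\c1cc(OC)c2OC(C)(C)C=Cc2c1)C(=O)O | intermediate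
11 | resorcinol | Oc1cccc(O)c1 | starting material
12 | 3-hydroxyphenyl (E)-3-methoxy-2-(8-methoxy-2,2-dimethyl-2H-chromen-6-yl)acrylate | CO/C=C(\c1cc(OC)c2OC(C)(C)C=Cc2c1)C(=O)Oc1cccc(O)c1 | intermediate
13 | (E)-1-(2,4-dihydroxyphenyl)-3-methoxy-2-(8-methoxy-2,2-dimethyl-2H-chromen-6-yl)prop-2-en-1-one | CO/C=C(\c1cc(OC)c2OC(C)(C)C=Cc2c1)C(=O)c1ccc(O)cc1O | intermediate
14 | 7-hydroxy-2-methoxy-3-(8-methoxy-2,2-dimethyl-2H-chromen-6-yl)chroman-4-one (transient, C2/C3 configuration undefined and erased on elimination) | COC1Oc2cc(O)ccc2C(=O)C1c1cc(OC)c2OC(C)(C)C=Cc2c1 | intermediate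
15 | 7-hydroxy-3-(8-methoxy-2,2-dimethyl-2H-chromen-6-yl)-4H-chromen-4-one | COc1cc(-c2coc3cc(O)ccc3c2=O)cc2c1OC(C)(C)C=C2 | target

Total step count: 6
Longest linear sequence: 6 steps (1 → 3 → 6 → 9 → 10 → 12 → 15)

Steps most likely to fail

1. Step 6 (bears the label).
 - What may go wrong: the radical pair may escape the solvent cage instead of recombining. The 2H-chromene may absorb competitively and undergo photochemical ring opening. The ketone and chromone may screen the light as they build up. Recombination may occur at C2. Ring closure may stay incomplete.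
 - Fallback (known chemistry, polar C-acylation by an aryl organometallic in place of the photochemical shift): it sets out from acid 10 and comes back to the route at ketone 13, and through it at 15.
 - Acid 10 would be converted with 1,1'-carbonyldiimidazole and N,O-dimethylhydroxylamine hydrochloride (THF, rt) into the Weinreb amide (E)-N,3-dimethoxy-N-methyl-2-(8-methoxy-2,2-dimethyl-2H-chromen-6-yl)acrylamide F1.
 - Purchased 4-bromoresorcinol would be protected (NaH, MOMCl, DMF, 0 °C) as 1-bromo-2,4-bis(methoxymethoxy)benzene F2. Bromine–lithium exchange (n-BuLi, THF, −78 °C) would give [2,4-bis(methoxymethoxy)phenyl]lithium F3, with the site of acylation fixed by the bromine.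
 - Addition of F3 to F1 should stop at the chelated adduct, since the amide has no α-hydrogen to lose. Aqueous NH4Cl would release (E)-1-[2,4-bis(methoxymethoxy)phenyl]-3-methoxy-2-(8-methoxy-2,2-dimethyl-2H-chromen-6-yl)prop-2-en-1-one F4.
 - Dilute HCl in MeOH at 40 °C would remove both acetals to give 13, which under the same acid should close to 15 with loss of methanol.

2. Step 5.
 - What may go wrong: the monoester may be acylated a second time. Acyl transfer from the hindered, donor-deactivated acid may be so slow that the O-acylisourea rearranges to the N-acylurea.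
 - Fallback (protecting-group control and acid chloride activation in place of statistical control): it sets out from 11 and 10 and comes back at 12.
 - Resorcinol 11, in excess, would be monosilylated (TBSCl, imidazole, DMF) to 3-[(tert-butyldimethylsilyl)oxy]phenol F5, so the statistical problem is moved onto a cheap compound.
 - Acid 10 would be converted under neutral conditions with 1-chloro-N,N,2-trimethylprop-1-en-1-amine (CH2Cl2, 0 °C) into (E)-3-methoxy-2-(8-methoxy-2,2-dimethyl-2H-chromen-6-yl)acryloyl chloride F6.
 - F6 would acylate F5 (pyridine, DMAP cat., CH2Cl2) to 3-[(tert-butyldimethylsilyl)oxy]phenyl (E)-3-methoxy-2-(8-methoxy-2,2-dimethyl-2H-chromen-6-yl)acrylate F7.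
 - HF·pyridine in THF/pyridine at 0 °C would then free the phenol to give 12.

3. Step 4.
 - What may go wrong: hydroxide may add to the β-carbon and displace methoxide, which leads on to deformylation. Alternatively, hydrolysis of the donor-stabilised ester may stall.
 - Fallback (an ester cleaved by palladium instead of hydroxide): it sets out from 6 and comes back at 10.
 - Ester 6 would be transesterified (allyl alcohol, Ti(OiPr)4 cat., reflux) to allyl 2-(8-methoxy-2,2-dimethyl-2H-chromen-6-yl)acetate F8.
 - Formylation with NaH and allyl formate in DMF, chosen to avoid ester scrambling, would give sodium 3-(allyloxy)-2-(8-methoxy-2,2-dimethyl-2H-chromen-6-yl)-3-oxoprop-1-en-1-olate F9.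
 - Methylation in the same flask with Me2SO4 would give allyl (E)-3-methoxy-2-(8-methoxy-2,2-dimethyl-2H-chromen-6-yl)acrylate F10.
 - Tsuji–Trost deallylation (Pd(PPh3)4 cat., morpholine, THF, rt) would release 10 without any hydroxide.

Further compounds
F1 | step 6 | (E)-N,3-dimethoxy-N-methyl-2-(8-methoxy-2,2-dimethyl-2H-chromen-6-yl)acrylamide | CO/C=C(\c1cc(OC)c2OC(C)(C)C=Cc2c1)C(=O)N(C)OC
F2 | step 6 | 1-bromo-2,4-bis(methoxymethoxy)benzene | COCOc1ccc(Br)c(OCOC)c1
F3 | step 6 | [2,4-bis(methoxymethoxy)phenyl]lithium | [Li]c1ccc(OCOC)cc1OCOC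
F4 | step 6 | (E)-1-[2,4-bis(methoxymethoxy)phenyl]-3-methoxy-2-(8-methoxy-2,2-dimethyl-2H-chromen-6-yl)prop-2-en-1-one | CO/C=C(\c1cc(OC)c2OC(C)(C)C=Cc2c1)C(=O)c1ccc(OCOC)cc1OCOC
F5 | step 5 | 3-[(tert-butyldimethylsilyl)oxy]phenol | CC(C)(C)[Si](C)(C)Oc1cccc(O)c1
F6 | step 5 | (E)-3-methoxy-2-(8-methoxy-2,2-dimethyl-2H-chromen-6-yl)acryloyl chloride | CO/C=C(\c1cc(OC)c2OC(C)(C)C=Cc2c1)C(Cl)=O
F7 | step 5 | 3-[(tert-butyldimethylsilyl)oxy]phenyl (E)-3-methoxy-2-(8-methoxy-2,2-dimethyl-2H-chromen-6-yl)acrylate | CO/C=C(\c1cc(OC)c2OC(C)(C)C=Cc2c1)C(=O)Oc1cccc(O[Si](C)(C)C(C)(C)C)c1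
F8 | step 4 | allyl 2-(8-methoxy-2,2-dimethyl-2H-chromen-6-yl)acetate | C=CCOC(=O)Cc1cc(OC)c2OC(C)(C)C=Cc2c1
F9 | step 4 | sodium 3-(allyloxy)-2-(8-methoxy-2,2-dimethyl-2H-chromen-6-yl)-3-oxoprop-1-en-1-olate | C=CCOC(=O)C(=C[O-])c1cc(OC)c2OC(C)(C)C=Cc2c1.[Na+]
F10 | step 4 | allyl (E)-3-methoxy-2-(8-methoxy-2,2-dimethyl-2H-chromen-6-yl)acrylate | CO/C=C(\c1cc(OC)c2OC(C)(C)C=Cc2c1)C(=O)OCC=C
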